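Ring C is disconnected at O1–C2 and C4–C4a, so that ring A appears as a free 2-alkyl-5-methoxyresorcinol (a C,O-dinucleophile) and C2–C3–C4 as 3-ethoxyacryloyl chloride. The key step, a magnesium-templated ortho-acylation followed in the same flask by oxa-Michael addition–elimination, forges both bonds and delivers the 8-alkyl-7-hydroxy-5-methoxychromone. It exploits the symmetry of ring A: the two free CH carbons (future C4a/C6) and the two hydroxyls (future O1/O7) are equivalent, so neither protection nor regiocontrol is needed. The side-chain stereocentre is taken from (R)-limonene oxide through a decarboxylative aryl–alkyl coupling; C2 is set last by rhodium-catalysed asymmetric 1,4-arylation of the chromone.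

Key step: step 8

Remark: compounds 1, 3, 14 and 18 are taken as commercially available, 3 as the usual cis/trans mixture of (+)-limonene oxide.
Remark: the (S)-configured diphosphine in step 9 is assumed, by analogy with rhodium-catalysed 1,4-arylation of cyclic enones, to deliver the aryl group to the Re face of C2; the sense is to be checked on 5,7-dimethoxychromone and the (R)-ligand used if it proves opposite.

Step 1
Reactants: 1 5-methoxybenzene-1,3-diol
Product: 2 1-methoxy-3,5-bis(methoxymethoxy)benzene
Conditions: MOMCl, i-Pr2NEt, CH2Cl2, 0 °C → rt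
Reagents that add atoms: chloromethyl methyl ether, COCCl
Why: Williamson-type O-alkylation converts both phenols into MOM acetals, which later direct lithiation to the ring carbon between them.

Step 2
Reactants: 3 (4R)-limonene 1,2-oxide (cis/trans mixture)
Product: 5 (3R)-6-oxo-3-(prop-1-en-2-yl)heptanal, via limonene-1,2-diol 4 (not isolated)
Conditions: H5IO6, THF/H2O, 0 °C → rt
Reagents that add atoms: water, O
Why: Acidic epoxide hydrolysis and Malaprade glycol cleavage open the ring between C1 and C2, so that both epoxide diastereomers should converge on one keto aldehyde whose only stereocentre is the untouched C4 of limonene.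

Step 3
Reactants: 5 (3R)-6-oxo-3-(prop-1-en-2-yl)heptanal
Product: 6 (3R)-6-oxo-3-(prop-1-en-2-yl)heptanoic acid
Conditions: NaClO2, NaH2PO4, 2-methyl-2-butene, t-BuOH/H2O, 0 °C → rt
Reagents that add atoms: sodium chlorite, [Na+].[O-]Cl=O
Why: The Pinnick oxidation is selective for the aldehyde, and the excess 2-methyl-2-butene scavenges HOCl so that the isopropenyl group should be spared.

Step 4
Reactants: 6 (3R)-6-oxo-3-(prop-1-en-2-yl)heptanoic acid
Product: 7 1,3-dioxo-1,3-dihydro-2H-isoindol-2-yl (3R)-6-oxo-3-(prop-1-en-2-yl)heptanoate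
Conditions: N-hydroxyphthalimide, N,N'-diisopropylcarbodiimide, DMAP (cat.), CH2Cl2, rt
Reagents that add atoms: N-hydroxyphthalimide, ON1C(=O)c2ccccc2C1=O
Why: Carbodiimide (Steglich-type) esterification gives the redox-active N-(acyloxy)phthalimide needed for decarboxylative coupling.

Step 5
Reactants: 2 1-methoxy-3,5-bis(methoxymethoxy)benzene; 7 1,3-dioxo-1,3-dihydro-2H-isoindol-2-yl (3R)-6-oxo-3-(prop-1-en-2-yl)heptanoate
Product: 10 (5R)-5-{[4-methoxy-2,6-bis(methoxymethoxy)phenyl]methyl}-6-methylhept-6-en-2-one, via aryllithium 8 (not isolated), via arylzinc chloride 9 (not isolated)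
Conditions: 2, n-BuLi, THF, 0 °C; ZnCl2, THF, 0 °C → rt; then 7, NiCl2(dme) (20 mol%), 4,4'-di-tert-butyl-2,2'-bipyridine (40 mol%), THF/DMF, rt
Reagents that add atoms: none
Why: Directed ortho-metalation should occur at the carbon flanked by both MOM acetals, transmetalation gives the arylzinc, and the nickel-catalysed decarboxylative Negishi coupling (single-electron reduction of the ester, loss of CO2, capture of the primary radical at nickel, reductive elimination) forms the aryl–CH2 bond without touching the stereocentre, which is β to the radical and keeps the configuration inherited from limonene.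

Step 6
Reactants: 10 (5R)-5-{[4-methoxy-2,6-bis(methoxymethoxy)phenyl]methyl}-6-methylhept-6-en-2-one
Product: 11 (5R)-5-{[4-methoxy-2,6-bis(methoxymethoxy)phenyl]methyl}-2,6-dimethylhept-6-en-2-ol
Conditions: MeMgBr, THF, −78 → 0 °C; aq. NH4Cl
Reagents that add atoms: methylmagnesium bromide, C[Mg]Br
Why: Grignard addition to the methyl ketone installs the tertiary alcohol of the hydrated side chain, and the MOM ethers and the alkene are inert to it.

Step 7
Reactants: 11 (5R)-5-{[4-methoxy-2,6-bis(methoxymethoxy)phenyl]methyl}-2,6-dimethylhept-6-en-2-ol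
Product: 13 2-[(2R)-5-hydroxy-5-methyl-2-(prop-1-en-2-yl)hexyl]-5-methoxybenzene-1,3-diol, via tris(trimethylsilyl) ether 12 (not isolated)
Conditions: TMSOTf, 2,2'-bipyridyl, MeCN, 0 °C → rt; H2O; then citric acid, MeOH, rt
Reagents that add atoms: none
Why: Silyl triflate/bipyridyl cleavage of aryl MOM acetals runs through pyridinium intermediates without free Brønsted acid, so the isopropenyl group should not cyclise onto the flanking phenols, and mild solvolysis then removes the TMS ethers.

Step 8
Reactants: 13 2-[(2R)-5-hydroxy-5-methyl-2-(prop-1-en-2-yl)hexyl]-5-methoxybenzene-1,3-diol; 14 (2E)-3-ethoxyprop-2-enoyl chloride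
Product: 17 7-hydroxy-8-[(2R)-5-hydroxy-5-methyl-2-(prop-1-en-2-yl)hexyl]-5-methoxy-4H-chromen-4-one, via bis(bromomagnesium) phenolate 15 (not isolated), via ethoxyenone 16 (not isolated)
Conditions: EtMgBr (2.05 equiv), Et2O/toluene, 0 °C → rt; 14 (1.0 equiv), toluene, rt → 60 °C; then AcOH, MeOH, rt
Reagents that add atoms: none
Why: Two equivalents of EtMgBr convert the two phenols into aryloxymagnesium bromides (the tertiary alcohol stays protonated), the acid chloride is bound by the magnesium on oxygen and delivered through a six-membered chelate to the adjacent free ring carbon, which forms C4–C4a by ortho-selective Friedel–Crafts acylation, and the released proton is taken up by phenolate so that no free acid meets the isopropenyl group. The resulting 2-hydroxyaryl β-ethoxyvinyl ketone 16 then closes through O1 onto the β-carbon (6-endo-trig oxa-Michael addition) and loses ethanol (addition–elimination), which forms O1–C2 and drives the sequence irreversibly to the aromatic 4-pyranone. The closest known reaction types are the metal-template ortho-acylation of aryloxymagnesium halides by α,β-unsaturated acid chlorides and the cyclisation of 2-hydroxyaryl β-alkoxyvinyl ketones to chromones. No stereocentre is created, since C2 is still trigonal, and the side-chain stereocentre is remote from all reacting atoms. The step needs C- over O-acylation, which the magnesium chelate in a non-coordinating solvent should secure, and mono-acylation, which the deactivating acyl group should secure. Regiochemistry needs no control, because ring A of 13 is symmetric about the axis through its alkylated and methoxylated carbons: the two free CH positions are equivalent and only the hydroxyl next to the new ketone can cyclise, so O1 is necessarily the oxygen flanking C8.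

Step 9
Reactants: 17 7-hydroxy-8-[(2R)-5-hydroxy-5-methyl-2-(prop-1-en-2-yl)hexyl]-5-methoxy-4H-chromen-4-one; 18 (4-hydroxy-2-methoxyphenyl)boronic acid
Product: 19 (2S)-7-hydroxy-2-(4-hydroxy-2-methoxyphenyl)-8-[(2R)-5-hydroxy-5-methyl-2-(prop-1-en-2-yl)hexyl]-5-methoxy-2,3-dihydro-4H-chromen-4-one
Conditions: [Rh(OH)(cod)]2 (3 mol%), (S)-MeO-F12-BIPHEP (6.6 mol%), 18 (3 equiv), toluene/H2O, 25–40 °C, no added base
Reagents that add atoms: none
Why: In this Hayashi–Miyaura asymmetric 1,4-addition the aryl group is transferred from boron to rhodium, the chromone C2=C3 bond inserts, and water protonates the rhodium enolate; the chiral diphosphine should direct the aryl group to the Re face of C2 and so give (2S) under catalyst control, independent of the remote side-chain centre, while base-free conditions avoid retro-oxa-Michael opening of the product.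

Compound list
1 | 5-methoxybenzene-1,3-diol | COc1cc(O)cc(O)c1 | starting material
2 | 1-methoxy-3,5-bis(methoxymethoxy)benzene | COCOc1cc(OC)cc(OCOC)c1 | intermediate
3 | (4R)-limonene 1,2-oxide, (4R)-1-methyl-4-(prop-1-en-2-yl)-7-oxabicyclo[4.1.0]heptane, cis/trans mixture | CC12OC1C[C@@H](CC2)C(C)=C | starting material
4 | (4R)-1-methyl-4-(prop-1-en-2-yl)cyclohexane-1,2-diol (limonene-1,2-diol, diastereomer mixture) | CC1(O)C(O)C[C@@H](CC1)C(C)=C | intermediate (not isolated)
5 | (3R)-6-oxo-3-(prop-1-en-2-yl)heptanal | O=CC[C@@H](CCC(C)=O)C(C)=C | intermediate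
6 | (3R)-6-oxo-3-(prop-1-en-2-yl)heptanoic acid | OC(=O)C[C@@H](CCC(C)=O)C(C)=C | intermediate
7 | 1,3-dioxo-1,3-dihydro-2H-isoindol-2-yl (3R)-6-oxo-3-(prop-1-en-2-yl)heptanoate | O=C(C[C@@H](CCC(C)=O)C(C)=C)ON1C(=O)c2ccccc2C1=O | intermediate
8 | [4-methoxy-2,6-bis(methoxymethoxy)phenyl]lithium | [Li]c1c(OCOC)cc(OC)cc1OCOC | intermediate (not isolated)
9 | [4-methoxy-2,6-bis(methoxymethoxy)phenyl]zinc chloride | Cl[Zn]c1c(OCOC)cc(OC)cc1OCOC | intermediate (not isolated)
10 | (5R)-5-{[4-methoxy-2,6-bis(methoxymethoxy)phenyl]methyl}-6-methylhept-6-en-2-one | COCOc1cc(OC)cc(OCOC)c1C[C@@H](CCC(C)=O)C(C)=C | intermediate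
11 | (5R)-5-{[4-methoxy-2,6-bis(methoxymethoxy)phenyl]methyl}-2,6-dimethylhept-6-en-2-ol | COCOc1cc(OC)cc(OCOC)c1C[C@@H](CCC(C)(C)O)C(C)=C | intermediate
12 | {[(5R)-5-{[4-methoxy-2,6-bis(trimethylsilyloxy)phenyl]methyl}-2,6-dimethylhept-6-en-2-yl]oxy}trimethylsilane | COc1cc(O[Si](C)(C)C)c(C[C@@H](CCC(C)(C)O[Si](C)(C)C)C(C)=C)c(O[Si](C)(C)C)c1 | intermediate (not isolated)
13 | 2-[(2R)-5-hydroxy-5-methyl-2-(prop-1-en-2-yl)hexyl]-5-methoxybenzene-1,3-diol | COc1cc(O)c(C[C@@H](CCC(C)(C)O)C(C)=C)c(O)c1 | intermediate
14 | (2E)-3-ethoxyprop-2-enoyl chloride | CCO/C=C/C(=O)Cl | starting material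
15 | bis(bromomagnesium) 2-[(2R)-5-hydroxy-5-methyl-2-(prop-1-en-2-yl)hexyl]-5-methoxybenzene-1,3-diolate | COc1cc(O[Mg]Br)c(C[C@@H](CCC(C)(C)O)C(C)=C)c(O[Mg]Br)c1 | intermediate (not isolated)
16 | (2E)-1-{2,4-dihydroxy-3-[(2R)-5-hydroxy-5-methyl-2-(prop-1-en-2-yl)hexyl]-6-methoxyphenyl}-3-ethoxyprop-2-en-1-one | CCO/C=C/C(=O)c1c(OC)cc(O)c(C[C@@H](CCC(C)(C)O)C(C)=C)c1O | intermediate (not isolated)
17 | 7-hydroxy-8-[(2R)-5-hydroxy-5-methyl-2-(prop-1-en-2-yl)hexyl]-5-methoxy-4H-chromen-4-one | C=C(C)[C@H](CCC(C)(C)O)Cc1c(O)cc(OC)c2c1OC=CC2=O | intermediate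
18 | (4-hydroxy-2-methoxyphenyl)boronic acid | OB(O)c1ccc(O)cc1OC | starting material
19 | (2S)-7-hydroxy-2-(4-hydroxy-2-methoxyphenyl)-8-[(2R)-5-hydroxy-5-methyl-2-(prop-1-en-2-yl)hexyl]-5-methoxy-2,3-dihydro-4H-chromen-4-one | C=C(C)[C@H](CCC(C)(C)O)Cc1c(O)cc(OC)c2c1O[C@H](c1ccc(O)cc1OC)CC2=O | target

Total step count: 9. Longest linear sequence: 8 steps (3 → 19, steps 2 to 9).

Steps most likely to fail

1. Step 8. The acid chloride may acylate a phenolate oxygen, or the ring twice, instead of the ortho carbon, or the enone may hydrolyse on quench before it cyclises. The fallback sets out from 13 and comes back at 17. It makes the O-acylation deliberate: 13 and 14 with Et3N in CH2Cl2 at −40 °C should give the mono-ester 3-hydroxy-2-[(2R)-5-hydroxy-5-methyl-2-(prop-1-en-2-yl)hexyl]-5-methoxyphenyl (2E)-3-ethoxyprop-2-enoate F1. Irradiation (300 nm, MeCN, rt) then triggers a photo-Fries rearrangement: the aryl O–acyl bond homolyses and the acyl radical recombines at the ortho or the para carbon. These are the two equivalent free positions of ring A, so both modes converge on ethoxyenone 16, which closes to 17 on treatment with AcOH. C4–C4a and O1–C2 are still formed in one operation.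

2. Step 5. Transmetalation and radical capture at nickel may be slow for the doubly ortho-substituted arylzinc, so that the primary homoallylic radical dimerises, is reduced or undergoes a 1,2-vinyl shift. The fallback sets out from 6 and 2 and comes back at 10; it replaces the radical coupling by a two-electron cross-coupling. Decarboxylative iodination of 6 (PhI(OAc)2, I2, hν) should give (5S)-5-(iodomethyl)-6-methylhept-6-en-2-one F2 (same spatial arrangement; the descriptor changes only through the rank of iodine). Zinc insertion (Zn, LiCl, THF) gives [(2S)-5-oxo-2-(prop-1-en-2-yl)hexyl]zinc iodide F3. Negishi coupling (Pd(OAc)2, SPhos, THF) with 2-iodo-5-methoxy-1,3-bis(methoxymethoxy)benzene F4, made from 2 by lithiation and I2, returns to 10.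

3. Step 9. Facial discrimination may be insufficient when the electron-rich chromone inserts into the ortho-substituted aryl–rhodium bond, or protodeboronation may outrun insertion. The fallback sets out from 17 and comes back at 19; it replaces asymmetric catalysis by kinetic resolution. Non-selective arylation of 17 with excess 18 ([Rh(OH)(cod)]2, rac-BINAP) gives the C2-epimer mixture (2RS)-7-hydroxy-2-(4-hydroxy-2-methoxyphenyl)-8-[(2R)-5-hydroxy-5-methyl-2-(prop-1-en-2-yl)hexyl]-5-methoxy-2,3-dihydro-4H-chromen-4-one F5. Asymmetric transfer hydrogenation (RuCl(p-cymene)[(R,R)-TsDPEN], HCO2H/Et3N, rt; the catalyst antipode matched to the (2R)-epimer) should reduce that epimer faster to (2R,4R)-2-(4-hydroxy-2-methoxyphenyl)-8-[(2R)-5-hydroxy-5-methyl-2-(prop-1-en-2-yl)hexyl]-5-methoxy-3,4-dihydro-2H-chromene-4,7-diol F6. The unreacted (2S)-ketone 19 is then separated by chromatography.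

Further compounds
F1 | step 8 | 3-hydroxy-2-[(2R)-5-hydroxy-5-methyl-2-(prop-1-en-2-yl)hexyl]-5-methoxyphenyl (2E)-3-ethoxyprop-2-enoate | CCO/C=C/C(=O)Oc1cc(OC)cc(O)c1C[C@@H](CCC(C)(C)O)C(C)=C
F2 | step 5 | (5S)-5-(iodomethyl)-6-methylhept-6-en-2-one | IC[C@@H](CCC(C)=O)C(C)=C
F3 | step 5 | [(2S)-5-oxo-2-(prop-1-en-2-yl)hexyl]zinc iodide | I[Zn]C[C@@H](CCC(C)=O)C(C)=C
F4 | step 5 | 2-iodo-5-methoxy-1,3-bis(methoxymethoxy)benzene | COCOc1cc(OC)cc(OCOC)c1I
F5 | step 9 | (2RS)-7-hydroxy-2-(4-hydroxy-2-methoxyphenyl)-8-[(2R)-5-hydroxy-5-methyl-2-(prop-1-en-2-yl)hexyl]-5-methoxy-2,3-dihydro-4H-chromen-4-one (C2-epimer mixture) | C=C(C)[C@H](CCC(C)(C)O)Cc1c(O)cc(OC)c2c1OC(c1ccc(O)cc1OC)CC2=O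
F6 | step 9 | (2R,4R)-2-(4-hydroxy-2-methoxyphenyl)-8-[(2R)-5-hydroxy-5-methyl-2-(prop-1-en-2-yl)hexyl]-5-methoxy-3,4-dihydro-2H-chromene-4,7-diol | C=C(C)[C@H](CCC(C)(C)O)Cc1c(O)cc(OC)c2c1O[C@@H](c1ccc(O)cc1OC)C[C@H]2O
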